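**Retrosynthetic overview**
1. Target 18 ⇐ global hydrogenolysis of the hexa-O-benzylated (2R,3R)-ester 17.
2. 17 ⇐ radical 1,2-acyloxy (Surzur–Tanner) shift of the gallate from C4 to C3 in bromo ester 16. The C3–O bond forms suprafacially, so it ends up cis to the C2 aryl group; this is the key step.
3. 16 ⇐ anti bromo-acyloxylation of (S)-flav-3-ene 10 with tri-O-benzylgallic acid 15 (15 ⇐ p-cresol).
4. 10 ⇐ catalytic enantioselective addition of the B-ring boronate (from 4-bromophenol) to chromene acetal 6; this sets C2, the only stereocentre made by asymmetric catalysis.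
5. Ring order: A ring (resorcinol, third oxygen by C–H borylation/oxidation) → pyran C ring (coumarin from ethyl propiolate) → B ring attached at C2 → galloyl ring attached at O4, then migrated to O3.

Assumption: the tartaric-acid-derived catalyst antipode that gives (S)-10 is used (both antipodes are available); ee is upgraded by recrystallisation of 10 or 17 if needed. None of this route has been run; conditions are by analogy to known reaction classes.

Abbreviations: MBn = 4-methylbenzyl; Bn = benzyl.

---

**Step 1**
Reactants: 1 resorcinol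
Product: 2, 1,3-bis[(4-methylbenzyl)oxy]benzene
Conditions: 4-MeC6H4CH2Br (2.2 equiv), K2CO3, DMF, 60 °C
Reagents that add atoms: 4-methylbenzyl bromide, Cc1ccc(CBr)cc1
Why: Williamson etherification; para-substituted benzyl groups are used on ring A because their rings carry no unhindered C–H, so they do not compete in the Ir borylation of step 2, yet they cleave by hydrogenolysis like benzyl.

**Step 2**
Reactants: 2
Product: 3, 3,5-bis[(4-methylbenzyl)oxy]phenol
Conditions: [Ir(cod)OMe]2 (1.5 mol %), dtbpy (3 mol %), B2pin2 (0.6 equiv), THF, 70 °C; then Oxone, acetone/H2O, rt (one pot)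
Reagents that add atoms: Oxone (supplies the phenolic O), [K+].[O-]S(=O)(=O)OO
Why: Sterically controlled Ir-catalysed C–H borylation occurs at C5, the only C–H not ortho to a substituent, and one-pot oxidation of the aryl boronate gives the phenol.

**Step 3**
Reactants: 3; 4 ethyl propiolate
Product: 5, 5,7-bis[(4-methylbenzyl)oxy]-2H-chromen-2-one (coumarin)
Conditions: Pd(OAc)2 (5 mol %), NaOAc, HCO2H, rt
Reagents that add atoms: none
Why: Trost-type Pd-catalysed hydroarylation/lactonisation of an electron-rich phenol with an alkynoate; the two ortho positions of 3 are equivalent, so only the 5,7-dioxygenated coumarin can form.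

**Step 4**
Reactants: 5
Product: 6, 2-ethoxy-5,7-bis[(4-methylbenzyl)oxy]-2H-chromene (racemic acetal)
Conditions: DIBAL-H (1.1 equiv), CH2Cl2, −78 °C; then EtOH, PPTS (cat.), rt (telescoped)
Reagents that add atoms: ethanol, CCO
Why: Partial reduction of the lactone to the lactol and acid-catalysed acetalisation via the stabilised benzopyrylium ion; the racemic acetal centre is erased in step 7.

**Step 5**
Reactants: 7 4-bromophenol
Product: 8, 1-(benzyloxy)-4-bromobenzene
Conditions: BnBr, K2CO3, acetone, reflux
Reagents that add atoms: benzyl bromide, BrCc1ccccc1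
Why: Williamson etherification to protect the B-ring phenol.

**Step 6**
Reactants: 8
Product: 9, [4-(benzyloxy)phenyl]boronic acid
Conditions: Mg, THF; B(OiPr)3, −78 °C → rt; aq. HCl
Reagents that add atoms: triisopropyl borate, CC(C)OB(OC(C)C)OC(C)C; water, O
Why: Grignard formation and borate quench/hydrolysis, a standard arylboronic acid synthesis.

**Step 7**
Reactants: 6; 9
Product: 10, (S)-2-[4-(benzyloxy)phenyl]-5,7-bis[(4-methylbenzyl)oxy]-2H-chromene
Conditions: 9 → ArB(OEt)2 in situ (EtOH, 4 Å MS, evaporate); tartaric-acid-derived bis-amide diol (10 mol %), Ce(OTf)4 or Yb(OTf)3 (5–9 mol %), EtOAc, −40 → −20 °C, dark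
Reagents that add atoms: none
Why: Chiral diol/Lewis acid-catalysed enantioselective boronate addition to a chromene acetal (Petasis-type addition to the benzopyrylium ion), in which the catalyst-bound boronate delivers the electron-rich aryl group to one face of C2 and so sets C2 as S.

**Step 8**
Reactants: 11 p-cresol
Product: 12, 3,5-dibromo-4-hydroxybenzaldehyde
Conditions: Br2 (2.1 equiv), o-dichlorobenzene, 35 °C; Br2 (2.1 equiv), 150–160 °C; then H2O, 100 °C
Reagents that add atoms: bromine, BrBr; water, O
Why: Electrophilic ortho,ortho-dibromination of the ring, then side-chain dibromination to the benzal bromide and hydrolysis to the aldehyde (the established process route to this compound).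

**Step 9**
Reactants: 12
Product: 13, 3,4,5-trihydroxybenzaldehyde
Conditions: Cu(acac)2 (5 mol %), oxalamide ligand BHMPO (5 mol %), LiOH·H2O, DMSO/H2O, 100 °C, Ar; then aq. HCl
Reagents that add atoms: lithium hydroxide, [Li+].[OH-]
Why: Cu-catalysed Ullmann-type hydroxylation of both aryl bromides; the para-formyl phenoxide is inert to Cannizzaro chemistry, and the air-sensitive product is used crude.

**Step 10**
Reactants: 13
Product: 14, 3,4,5-tris(benzyloxy)benzaldehyde
Conditions: BnBr (3.5 equiv), K2CO3, DMF, 60 °C
Reagents that add atoms: benzyl bromide, BrCc1ccccc1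
Why: Exhaustive Williamson benzylation of the three phenols.

**Step 11**
Reactants: 14
Product: 15, 3,4,5-tris(benzyloxy)benzoic acid
Conditions: NaClO2, NaH2PO4, 2-methyl-2-butene, t-BuOH/THF/H2O, rt
Reagents that add atoms: sodium chlorite, [Na+].[O-]Cl=O
Why: Pinnick oxidation converts the aldehyde to the acid without touching the benzyl ethers.

**Step 12**
Reactants: 10; 15
Product: 16, (2R,3R,4R)-2-[4-(benzyloxy)phenyl]-3-bromo-5,7-bis[(4-methylbenzyl)oxy]chroman-4-yl 3,4,5-tris(benzyloxy)benzoate (2,3-trans, 3,4-trans; ester at C4 cis to the C2 aryl)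
Conditions: NBS (1.05 equiv), 15 (2 equiv, half as its Bu4N salt), 4 Å MS, CH2Cl2, −78 → −30 °C, dark; used promptly
Reagents that add atoms: N-bromosuccinimide, O=C1CCC(=O)N1Br
Why: Bromo-acyloxylation (co-halogenation) of the electron-rich styrenyl alkene, in which Br+ adds to C3 on the face anti to the C2 aryl and the carboxylate opens the bromonium/benzylic cation at C4 anti to bromine, placing the gallate on the same face as the aryl.

**Step 13 (key step)**
Reactants: 16
Product: 17, (2R,3R)-2-[4-(benzyloxy)phenyl]-5,7-bis[(4-methylbenzyl)oxy]chroman-3-yl 3,4,5-tris(benzyloxy)benzoate (2,3-cis)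
Conditions: (Me3Si)3SiH (1.3 equiv) and AIBN (0.2 equiv) added by syringe pump over 6 h to 16 in refluxing benzene (0.005 M)
Reagents that add atoms: none
Why: Surzur–Tanner β-(acyloxy)alkyl radical rearrangement, in which Br abstraction gives the C3 radical and the C4 gallate shifts suprafacially (five-membered cyclic transition state or contact radical-cation/carboxylate pair) to C3, driven by formation of the trialkoxy-benzylic C4 radical, which then takes H from the silane. The new C3–O bond therefore forms on the face the ester already occupied, cis to the untouched C2 aryl, as in the known cis-1,2-acyloxy shift of glycosyl radicals; high dilution and the slow H-donor suppress premature reduction.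

**Step 14**
Reactants: 17
Product: 18, (2R,3R)-5,7-dihydroxy-2-(4-hydroxyphenyl)chroman-3-yl 3,4,5-trihydroxybenzoate (target)
Conditions: H2 (1 atm), 20 % Pd(OH)2/C, THF/MeOH, rt
Reagents that add atoms: none
Why: Global hydrogenolysis of all six benzyl-type ethers under neutral conditions that leave the ester, the C2–O bond and both stereocentres intact.

---

**Compound list**
1 | resorcinol | Oc1cccc(O)c1 | starting material
2 | 1,3-bis[(4-methylbenzyl)oxy]benzene | Cc1ccc(COc2cccc(OCc3ccc(C)cc3)c2)cc1 | intermediate
3 | 3,5-bis[(4-methylbenzyl)oxy]phenol | Cc1ccc(COc2cc(O)cc(OCc3ccc(C)cc3)c2)cc1 | intermediate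
4 | ethyl propiolate | CCOC(=O)C#C | starting material
5 | 5,7-bis[(4-methylbenzyl)oxy]coumarin | O=C1C=Cc2c(OCc3ccc(C)cc3)cc(OCc3ccc(C)cc3)cc2O1 | intermediate
6 | 2-ethoxy-5,7-bis[(4-methylbenzyl)oxy]-2H-chromene (racemic) | CCOC1C=Cc2c(OCc3ccc(C)cc3)cc(OCc3ccc(C)cc3)cc2O1 | intermediate
7 | 4-bromophenol | Oc1ccc(Br)cc1 | starting material
8 | 1-(benzyloxy)-4-bromobenzene | Brc1ccc(OCc2ccccc2)cc1 | intermediate
9 | [4-(benzyloxy)phenyl]boronic acid | OB(O)c1ccc(OCc2ccccc2)cc1 | intermediate
10 | (S)-2-[4-(benzyloxy)phenyl]-5,7-bis[(4-methylbenzyl)oxy]-2H-chromene | C1=Cc2c(OCc3ccc(C)cc3)cc(OCc3ccc(C)cc3)cc2O[C@@H]1c1ccc(OCc2ccccc2)cc1 | intermediate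
11 | p-cresol | Cc1ccc(O)cc1 | starting material
12 | 3,5-dibromo-4-hydroxybenzaldehyde | O=Cc1cc(Br)c(O)c(Br)c1 | intermediate
13 | 3,4,5-trihydroxybenzaldehyde | O=Cc1cc(O)c(O)c(O)c1 | intermediate
14 | 3,4,5-tris(benzyloxy)benzaldehyde | O=Cc1cc(OCc2ccccc2)c(OCc2ccccc2)c(OCc2ccccc2)c1 | intermediate
15 | 3,4,5-tris(benzyloxy)benzoic acid | OC(=O)c1cc(OCc2ccccc2)c(OCc2ccccc2)c(OCc2ccccc2)c1 | intermediate
16 | (2R,3R,4R)-2-[4-(benzyloxy)phenyl]-3-bromo-5,7-bis[(4-methylbenzyl)oxy]chroman-4-yl 3,4,5-tris(benzyloxy)benzoate | Br[C@H]1[C@H](OC(=O)c2cc(OCc3ccccc3)c(OCc3ccccc3)c(OCc3ccccc3)c2)c2c(OCc3ccc(C)cc3)cc(OCc3ccc(C)cc3)cc2O[C@@H]1c1ccc(OCc2ccccc2)cc1 | intermediate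
17 | (2R,3R)-2-[4-(benzyloxy)phenyl]-5,7-bis[(4-methylbenzyl)oxy]chroman-3-yl 3,4,5-tris(benzyloxy)benzoate | O=C(O[C@@H]1Cc2c(OCc3ccc(C)cc3)cc(OCc3ccc(C)cc3)cc2O[C@@H]1c1ccc(OCc2ccccc2)cc1)c1cc(OCc2ccccc2)c(OCc2ccccc2)c(OCc2ccccc2)c1 | intermediate
18 | (2R,3R)-5,7-dihydroxy-2-(4-hydroxyphenyl)chroman-3-yl 3,4,5-trihydroxybenzoate | O=C(O[C@@H]1Cc2c(O)cc(O)cc2O[C@@H]1c1ccc(O)cc1)c1cc(O)c(O)c(O)c1 | target

---

**Total step count:** 14
**Longest linear sequence:** 8 steps (1 → 2 → 3 → 4 → 7 → 12 → 13 → 14)

**Three steps most likely to fail**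
1. Step 13 (radical gallate shift). The risks are premature reduction of the C3 radical, a competing 1,2-aryl shift from C2 to C3, or escape of the ion pair with loss of cis fidelity. Fallback: drop the migration; hydroborate/oxidise 10 to the 2,3-trans-flavan-3-ol, invert C3 by Dess–Martin oxidation and L-Selectride reduction, then esterify the cis-alcohol with 15 (DCC/DMAP).
2. Step 12 (bromo-acyloxylation). The risks are bromination of the very electron-rich A ring, oxidation of 10 to the flavylium ion, or solvolysis of the labile C4 ester. Fallback: make 16 in two stages via the known type of trans,trans-bromohydrin (NBS, aqueous acetone) followed by acylation of the C4 alcohol with the acid chloride of 15.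
3. Step 7 (enantioselective boronate addition). The risk is low ee or low reactivity with the strongly stabilised 5,7-dialkoxybenzopyrylium ion. Fallback: set C2 by Pd(II)/(R)-t-BuPyOx-catalysed conjugate addition of 9 to the corresponding 5,7-bis(MBn-oxy)chromone to give the (S)-flavanone, then α-brominate (trans-3-Br), reduce with NaBH4 (2,4-cis-4-ol) and acylate with 15 to reach 16 without passing through 10.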